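The pitfall is to set the last J of elm beside the last J of cedar as if temperature were the one difference between them: their charges differ too.

| flask | L | temperature | remark | time |
|---|---|---|---|---|
| elm | 0.10 M | 1 °C | run made earlier |  |
| cedar | 0.16 M | 26 °C | run made earlier |  |
| south | 0.21 M | 5 °C |  | 3.0 d |
| south-west | 0.21 M | 20 °C |  | 3.0 d |
| east | 0.21 M | 35 °C |  | 3.0 d |
| south-east | 0.21 M | −10 °C |  | 3.0 d |

elm run (percent of the L charged)

| time / d | J / % | Z / % |
|---|---|---|
| 0.208 | 19.0 | 47.1 |
| 0.333 | 25.1 | 52.2 |
| 0.500 | 29.3 | 54.6 |
| 0.833 | 33.7 | 57.2 |
| 1.67 | 36.7 | 56.9 |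
| 2.50 | 40.7 | 57.3 |

cedar run (percent of the L charged)

| time / h | J / % | Z / % |
|---|---|---|
| 1.33 | 46.3 | 43.5 |
| 4.00 | 51.0 | 44.5 |
| 8.00 | 50.7 | 46.1 |
| 10.0 | 54.3 | 45.3 |
| 15.0 | 53.6 | 46.2 |
| 20.0 | 52.9 | 47.2 |

(each reading ± 1 percentage point)

- the flask with the highest share of J in all that became J or Z or G ("all alike" if they lie within 1.5 percentage points) (south / south-west / east / south-east / all alike)
- share of J in all that became J or Z or G, south
- share of J in all that became J or Z or G, south-west
- share of J in all that became J or Z or G, east
- share of J in all that became J or Z or G, south-east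

- percentages count the L that a species holds: one Z counts as two
- percentages count the L that a species holds: one G counts as three
- a reading or a percentage of J counts all its forms, free or not

1. Write the balance of L as I read it. L leaves by ring closure, first order in [L], and by dimer formation, second order in [L]. The L going to J over the L going to Z is then W/[L], where W is a concentration that depends on temperature. This W is the effective molarity.

2. As a crude reading, put the charge [L]₀ in place of the falling [L], so that W is the charge times J over Z. The last readings give 0.0710 M for elm and 0.179 M for cedar, each with the scatter of its readings.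

3. Now turn the question round. The four flasks share one charge, and on this crude reading the share of J in J and Z is W/(W+[L]₀), so on this reading east could lose its lead if W stopped rising with temperature. A flat W would put that share in cedar at 30.7%. The readings give 52.8%, a gap of 22 percentage points against a scatter of 1 point.

4. My own reckoning lets W grow by a constant factor per degree. That gives 0.250 M for east and, for south-east, the [L]₀ at which this crude reading puts J and Z equal at that temperature, 0.0473 M. My shares of J in J and Z are 28.2% for south, 40.6% for south-west, 54.4% for east and 18.4% for south-east, so east leads.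

5. The forecast, on its own formula, says “ring closure gains with heat” and names east, with 30%, 42%, 54% and 18% in the same order. Its south stands above mine.

The flasks give east, with 30.4%, 42.2%, 54.2% and 16.8% in that order, east highest.

    L → J (k = 0.760 h⁻¹, Ea = 80.0 kJ mol⁻¹)
    2 L → Z (k = 7.04 M⁻¹ h⁻¹, Ea = 50.0 kJ mol⁻¹)
    L + Z → G (k = 0.343 M⁻¹ h⁻¹, Ea = 73.0 kJ mol⁻¹)
    L + J ⇌ X, settled at all times (K = 3.70 M⁻¹, ΔH = −44.0 kJ mol⁻¹)
    (constants at 20 °C)

Carry W to the neighbour of south-east, which keeps the temperature and the time but is charged with 0.84 M of L. On south-east itself, 0.0473 M gave 18.4% of J in J and Z, and the flask has 16.8% of J in J, Z and G, at a conversion of 97.1%. On the neighbour, the same W gives 5.33% of J in J and Z, and the flask has 6.24% of J in J, Z and G, below south-east. At 3.00 d that neighbour holds 6.13% as J, bound forms counted, 3.41% as G, and 0.83% of its charge as free L.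

(The data come from a simulation on assumed constants, noise included.)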